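In the early minutes of the green run, which is the asked flask followed up to 90.0 min, you count turnovers: multiply the fraction of starting material turned into target by 556, the starting material charged per catalyst charged.

- green: starting material 0.050 M; reagent 0.060 M; free catalyst 90 µM; impurity 81 µM; the very flask that is asked about, followed so far
- flask: starting material 0.050 M; reagent 0.0600 M; free catalyst 90 µM; impurity 81 µM; time 4.0 h

green run (percent of the starting material charged): time / min: target / % = 12.0: 2.6; 30.0: 6.9; 60.0: 11.1; 90.0: 15.5

(standard deviation of a reading: 0.3 percentage points)

- the numbers in the tables scatter by 0.3 percentage points (one standard deviation)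
- candidate steps: catalyst intermediate B <-> catalyst intermediate C; free catalyst + impurity -> spent catalyst; reagent + free catalyst <-> catalyst intermediate A; catalyst intermediate A -> released group + catalyst intermediate B; catalyst intermediate D -> free catalyst + target; starting material + catalyst intermediate C -> catalyst intermediate D

* amount of target in percent of the starting material charged, at 25 min, 80 min and 4.0 h

In the green run the count reaches 38.3 turnovers at 30.0 min, so each charged catalyst starts at about 76.7 h⁻¹. From 30.0 min to 90.0 min the green run climbs to 86.1 turnovers. That gives the late turnover frequency, the turnovers per charged catalyst per hour over that stretch: 47.8 h⁻¹. Both are readings and carry the scatter.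

In the middle of the green run the frequency has dropped to 62.3 % of its opening value, a loss larger than the 15.5 % of starting material turned into target by 90.0 min. So look at the catalyst. The impurity charge equals 90.0 % of the catalyst charge, and the candidate step spends them one for one.

For the end of this flask, my own reckoning takes one more drop of the same ratio. The stretch from 90.0 min to 4.0 h then runs at 29.8 h⁻¹, which brings the count to 161 turnovers, or 29.0 % target.

The forecast gives 5.8 %, 14.1 % and 30 %, and its ground for the last value is: “Continued poisoning and mild substrate depletion favour the lower end”.

This flask gives 5.55 %, 14.2 % and 28.3 %.

    catalyst intermediate B ⇌ catalyst intermediate C (K = 0.410, k = 0.210 s⁻¹)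
    free catalyst + impurity → spent catalyst (k = 20.0 M⁻¹ s⁻¹)
    reagent + free catalyst ⇌ catalyst intermediate A (K = 180 M⁻¹, k = 3.90 M⁻¹ s⁻¹)
    catalyst intermediate A → released group + catalyst intermediate B (k = 0.170 s⁻¹)
    catalyst intermediate D → free catalyst + target (k = 0.0850 s⁻¹)
    starting material + catalyst intermediate C → catalyst intermediate D (k = 4.70 M⁻¹ s⁻¹)

That last value is 157 turnovers at 4.0 h, and the forecast stands within its margin. Switching the impurity step off moves the shown readings by 12 scatter widths, root mean square. Now apply the late turnover frequency once more. From 4.0 h to 8.00 h this flask's target rises from 28.3 % to 39.9 %, which is 16.0 h⁻¹, about a third of the 47.8 h⁻¹ read from the green run.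

The numbers in the tables come from a simulation for an exercise, and the scatter is random.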